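**Plan**

- Retrosynthesis: the (E)-2-alkyl-2-enal is cut at its C=C bond (aldol retron). This shows the target to be the self-condensation dimer of one aldehyde, N-Boc-12-[(2R,5S,6S)-5-hydroxy-6-methylpiperidin-2-yl]dodecanal, so a single monomer supplies both piperidine rings.
- In the monomer (ring numbering N1, C2 methyl, C3 hydroxyl, C6 chain) the piperidine is not closed as a six-membered ring. The segment C3(O)–C4–C5–C6(N), with N1–C2(Me) hanging from C3, is the retron of a 5-alkyl-2-(1-aminoethyl)furan. The five-membered furan is enlarged oxidatively to the six-membered ring: furan C2–C5 become C3–C6, the furan O becomes the C3 oxygen, and N1 closes onto C6.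
- Forward order: C12 chain onto furan, acetylation, asymmetric reductive amination, furan-to-pyridinone ring expansion, reduction at C6 and then C3, hydrogenation, oxidation to the aldehyde, aldol dimerisation that joins the two chains, deprotection.
- Stereochemistry: C2 (S) from (S)-tert-butanesulfinamide; C6 (R) by hydride delivery to the N-acyliminium ion anti to the C2 methyl group (stereoconvergent); C3 (S) by Luche reduction anti to the same methyl group; the E enal by thermodynamic control in the condensation.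

Key step: step 6

Remark: hemiaminal 15 is expected as a mixture of C6 epimers in ring–chain equilibrium with 14; this is immaterial because step 7 resets C6.

**Route**

Step 1
Reactants: 1 12-bromododecan-1-ol
Product: 2 benzyl 12-bromododecyl ether
Conditions: BnOC(=NH)CCl3, TfOH (cat.), CH2Cl2/cyclohexane, 0 °C to rt
Reagents that add atoms: benzyl 2,2,2-trichloroacetimidate, ClC(Cl)(Cl)C(=N)OCc1ccccc1
Why: Acid-catalysed O-benzylation with a trichloroacetimidate protects the alcohol without generating an alkoxide that would displace the primary bromide.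

Step 2
Reactants: 3 furan; 2 benzyl 12-bromododecyl ether
Product: 5 2-[12-(benzyloxy)dodecyl]furan, via 2-furyllithium 4 (not isolated)
Conditions: furan (excess), n-BuLi, THF, −78 to 0 °C; then 2, DMPU, 0 °C to rt
Reagents that add atoms: none
Why: α-Lithiation of furan followed by SN2 alkylation of 2-furyllithium with a primary alkyl bromide is the standard entry to 2-alkylfurans.

Step 3
Reactants: 5 2-[12-(benzyloxy)dodecyl]furan; 6 N-methoxy-N-methylacetamide
Product: 8 1-{5-[12-(benzyloxy)dodecyl]furan-2-yl}ethan-1-one, via 5-lithiofuran 7 (not isolated)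
Conditions: n-BuLi, THF, −78 to 0 °C; then 6, −78 °C to rt; H2O
Reagents that add atoms: none
Why: The remaining furan α-position is lithiated selectively and the N-methoxy-N-methylamide (Weinreb ketone synthesis) stops at the ketone through its chelated tetrahedral intermediate.

Step 4
Reactants: 8 1-{5-[12-(benzyloxy)dodecyl]furan-2-yl}ethan-1-one; 9 (S)-2-methylpropane-2-sulfinamide
Product: 11 (S)-N-[(1S)-1-{5-[12-(benzyloxy)dodecyl]furan-2-yl}ethyl]-2-methylpropane-2-sulfinamide, via N-sulfinyl ketimine 10 (not isolated)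
Conditions: Ti(OEt)4, THF, 65 °C; then NaBH4, −48 °C; MeOH, brine
Reagents that add atoms: none
Why: Ti(OEt)4-mediated condensation gives the (E)-N-sulfinyl ketimine, and borohydride delivered through a six-membered transition state with boron bound to the sulfinyl oxygen should give the (S)-configured carbon that becomes C2 (diastereoselective sulfinyl-imine reductive amination, minor diastereomer removed by chromatography).

Step 5
Reactants: 11 (S)-N-[(1S)-1-{5-[12-(benzyloxy)dodecyl]furan-2-yl}ethyl]-2-methylpropane-2-sulfinamide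
Product: 13 tert-butyl N-[(1S)-1-{5-[12-(benzyloxy)dodecyl]furan-2-yl}ethyl]carbamate, via amine hydrochloride 12 (not isolated)
Conditions: HCl (4 M in dioxane), MeOH, 0 °C; evaporate; Boc2O, Et3N, CH2Cl2, rt
Reagents that add atoms: di-tert-butyl dicarbonate, CC(C)(C)OC(=O)OC(=O)OC(C)(C)C
Why: Acidic methanolysis cleaves the N–S bond and the liberated amine is acylated by Boc2O, the carbamate then serving as ring nitrogen nucleophile, N-acyliminium activator and A(1,3) control element (auxiliary removal and carbamate protection).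

Step 6
Reactants: 13 tert-butyl N-[(1S)-1-{5-[12-(benzyloxy)dodecyl]furan-2-yl}ethyl]carbamate
Product: 15 tert-butyl (2S)-6-[12-(benzyloxy)dodecyl]-6-hydroxy-2-methyl-3-oxo-3,6-dihydropyridine-1(2H)-carboxylate (C6 epimers), via (Z)-enedione carbamate 14 (not isolated)
Conditions: mCPBA (1.2 equiv), CH2Cl2, 0 °C to rt
Reagents that add atoms: 3-chloroperoxybenzoic acid (mCPBA), OOC(=O)c1cccc(Cl)c1
Why: The peracid oxidises the electron-rich 2,5-dialkylfuran, the oxidised ring opens to the (Z)-ene-1,4-dione 14 whose cis geometry is inherited from the furan, and the carbamate N–H adds to the C6 ketone to give hemiaminal 15, so that furan C2–C5 become ring atoms C3–C6, the furan oxygen becomes the C3 carbonyl oxygen and N1 and C2 enter from the side chain. The closest known reaction type is the aza-Achmatowicz oxidative ring expansion of N-acyl and N-sulfonyl furfurylamines, applied here to a 2,5-disubstituted furan. The one ring that closes, by the N1–C6 bond, does so in a 6-exo-trig mode (nitrogen onto the ketone carbonyl), which only the Z-enedione can reach. The only new stereocentre is the hemiaminal carbon C6, set reversibly under thermodynamic control and free to be non-uniform because step 7 erases it, while C2 is untouched since no bond to it is made or broken. The step needs chemoselectivity for the furan over the benzyl ether and the carbamate, which the far higher nucleophilicity of the dialkylfuran towards the peracid should secure, and it needs C2 (now α to a ketone) to keep its configuration, which the non-basic medium and the A(1,3) strain that disfavours enolisation next to the N-Boc group should secure.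

Step 7
Reactants: 15 tert-butyl (2S)-6-[12-(benzyloxy)dodecyl]-6-hydroxy-2-methyl-3-oxo-3,6-dihydropyridine-1(2H)-carboxylate
Product: 17 tert-butyl (2S,6R)-6-[12-(benzyloxy)dodecyl]-2-methyl-3-oxo-3,6-dihydropyridine-1(2H)-carboxylate, via N-acyliminium ion 16 (not isolated)
Conditions: Et3SiH (5 equiv), BF3·OEt2 (2 equiv), CH2Cl2, −78 to −40 °C
Reagents that add atoms: none
Why: The Lewis acid ionises the tertiary hemiaminal (and recloses any 14) to the planar N-acyliminium ion, and the silane delivers hydride to C6 from the face anti to the C2 methyl group, held pseudoaxial by A(1,3) strain with N-Boc, so both C6 epimers should converge on the 2,6-cis (6R) product (ionic hydrogenation of an N,O-hemiaminal through an N-acyliminium ion).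

Step 8
Reactants: 17 tert-butyl (2S,6R)-6-[12-(benzyloxy)dodecyl]-2-methyl-3-oxo-3,6-dihydropyridine-1(2H)-carboxylate
Product: 18 tert-butyl (2S,3S,6R)-6-[12-(benzyloxy)dodecyl]-3-hydroxy-2-methyl-3,6-dihydropyridine-1(2H)-carboxylate
Conditions: NaBH4, CeCl3·7H2O, MeOH, −78 °C
Reagents that add atoms: none
Why: Luche 1,2-reduction of the enone, in which hydride attacks C3 from the face opposite the pseudoaxial C2 methyl group so that the hydroxyl should end cis to it (3S).

Step 9
Reactants: 18 tert-butyl (2S,3S,6R)-6-[12-(benzyloxy)dodecyl]-3-hydroxy-2-methyl-3,6-dihydropyridine-1(2H)-carboxylate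
Product: 19 tert-butyl (2S,3S,6R)-3-hydroxy-6-(12-hydroxydodecyl)-2-methylpiperidine-1-carboxylate
Conditions: H2 (1 atm), 10% Pd/C, EtOAc/EtOH, rt
Reagents that add atoms: none
Why: Heterogeneous hydrogenation saturates C4=C5 and hydrogenolyses the benzyl ether in one operation without touching the carbamate or the three stereocentres.

Step 10
Reactants: 19 tert-butyl (2S,3S,6R)-3-hydroxy-6-(12-hydroxydodecyl)-2-methylpiperidine-1-carboxylate
Product: 20 tert-butyl (2S,3S,6R)-3-hydroxy-2-methyl-6-(12-oxododecyl)piperidine-1-carboxylate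
Conditions: TEMPO (10 mol%), PhI(OAc)2 (1.1 equiv), CH2Cl2, rt
Reagents that add atoms: none
Why: Oxoammonium-mediated (TEMPO) oxidation is selective for the primary alcohol over the hindered secondary C3 hydroxyl and stops at the aldehyde.

Step 11
Reactants: 20 tert-butyl (2S,3S,6R)-3-hydroxy-2-methyl-6-(12-oxododecyl)piperidine-1-carboxylate (two molecules)
Product: 22 tert-butyl (2S,3S,6R)-6-{(12E)-23-[(2R,5S,6S)-1-(tert-butoxycarbonyl)-5-hydroxy-6-methylpiperidin-2-yl]-13-formyltricos-12-en-1-yl}-3-hydroxy-2-methylpiperidine-1-carboxylate, via aldol adduct 21 (not isolated)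
Conditions: pyrrolidine (20 mol%), PhCO2H (20 mol%), toluene, rt to 40 °C
Reagents that add atoms: none
Why: Amine-catalysed self-aldol addition of two molecules of 20 followed by dehydration in the flask should give the thermodynamically preferred (E)-2-alkyl-2-enal with the β-chain trans to the formyl group (aldol condensation, mirroring the presumed biosynthetic dimerisation).

Step 12
Reactants: 22 tert-butyl (2S,3S,6R)-6-{(12E)-23-[(2R,5S,6S)-1-(tert-butoxycarbonyl)-5-hydroxy-6-methylpiperidin-2-yl]-13-formyltricos-12-en-1-yl}-3-hydroxy-2-methylpiperidine-1-carboxylate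
Product: 23 (2E)-2-{10-[(2R,5S,6S)-5-hydroxy-6-methylpiperidin-2-yl]decyl}-14-[(2R,5S,6S)-5-hydroxy-6-methylpiperidin-2-yl]tetradec-2-enal
Conditions: TFA/CH2Cl2 (1:4), 0 °C to rt; aq. NaHCO3
Reagents that add atoms: none
Why: Acidolysis of both tert-butyl carbamates leaves the enal and all six stereocentres untouched and should give the target after basic work-up (Boc cleavage).

**Compound list**

1 | 12-bromododecan-1-ol | OCCCCCCCCCCCCBr | starting material
2 | benzyl 12-bromododecyl ether | BrCCCCCCCCCCCCOCc1ccccc1 | intermediate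
3 | furan | c1ccoc1 | starting material
4 | 2-furyllithium | [Li]c1ccco1 | intermediate
5 | 2-[12-(benzyloxy)dodecyl]furan | c1coc(CCCCCCCCCCCCOCc2ccccc2)c1 | intermediate
6 | N-methoxy-N-methylacetamide | CC(=O)N(C)OC | starting material
7 | {5-[12-(benzyloxy)dodecyl]furan-2-yl}lithium | [Li]c1ccc(CCCCCCCCCCCCOCc2ccccc2)o1 | intermediate
8 | 1-{5-[12-(benzyloxy)dodecyl]furan-2-yl}ethan-1-one | CC(=O)c1ccc(CCCCCCCCCCCCOCc2ccccc2)o1 | intermediate
9 | (S)-2-methylpropane-2-sulfinamide | CC(C)(C)[S@](=O)N | starting material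
10 | (S)-N-[(1E)-1-{5-[12-(benzyloxy)dodecyl]furan-2-yl}ethylidene]-2-methylpropane-2-sulfinamide | CC(C)(C)[S@](=O)/N=C(\C)c1ccc(CCCCCCCCCCCCOCc2ccccc2)o1 | intermediate
11 | (S)-N-[(1S)-1-{5-[12-(benzyloxy)dodecyl]furan-2-yl}ethyl]-2-methylpropane-2-sulfinamide | CC(C)(C)[S@](=O)N[C@@H](C)c1ccc(CCCCCCCCCCCCOCc2ccccc2)o1 | intermediate
12 | (1S)-1-{5-[12-(benzyloxy)dodecyl]furan-2-yl}ethan-1-aminium chloride | C[C@H]([NH3+])c1ccc(CCCCCCCCCCCCOCc2ccccc2)o1.[Cl-] | intermediate
13 | tert-butyl N-[(1S)-1-{5-[12-(benzyloxy)dodecyl]furan-2-yl}ethyl]carbamate | C[C@H](NC(=O)OC(C)(C)C)c1ccc(CCCCCCCCCCCCOCc2ccccc2)o1 | intermediate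
14 | tert-butyl N-[(2S,4Z)-18-(benzyloxy)-3,6-dioxooctadec-4-en-2-yl]carbamate | C[C@H](NC(=O)OC(C)(C)C)C(=O)/C=C\C(=O)CCCCCCCCCCCCOCc1ccccc1 | intermediate
15 | tert-butyl (2S)-6-[12-(benzyloxy)dodecyl]-6-hydroxy-2-methyl-3-oxo-3,6-dihydropyridine-1(2H)-carboxylate (C6 epimers) | C[C@H]1C(=O)C=CC(O)(CCCCCCCCCCCCOCc2ccccc2)N1C(=O)OC(C)(C)C | intermediate
16 | (2S)-6-[12-(benzyloxy)dodecyl]-1-(tert-butoxycarbonyl)-2-methyl-3-oxo-2,3-dihydropyridin-1-ium | C[C@H]1C(=O)C=CC(CCCCCCCCCCCCOCc2ccccc2)=[N+]1C(=O)OC(C)(C)C | intermediate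
17 | tert-butyl (2S,6R)-6-[12-(benzyloxy)dodecyl]-2-methyl-3-oxo-3,6-dihydropyridine-1(2H)-carboxylate | C[C@H]1C(=O)C=C[C@@H](CCCCCCCCCCCCOCc2ccccc2)N1C(=O)OC(C)(C)C | intermediate
18 | tert-butyl (2S,3S,6R)-6-[12-(benzyloxy)dodecyl]-3-hydroxy-2-methyl-3,6-dihydropyridine-1(2H)-carboxylate | C[C@H]1[C@@H](O)C=C[C@@H](CCCCCCCCCCCCOCc2ccccc2)N1C(=O)OC(C)(C)C | intermediate
19 | tert-butyl (2S,3S,6R)-3-hydroxy-6-(12-hydroxydodecyl)-2-methylpiperidine-1-carboxylate | C[C@H]1[C@@H](O)CC[C@@H](CCCCCCCCCCCCO)N1C(=O)OC(C)(C)C | intermediate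
20 | tert-butyl (2S,3S,6R)-3-hydroxy-2-methyl-6-(12-oxododecyl)piperidine-1-carboxylate | C[C@H]1[C@@H](O)CC[C@@H](CCCCCCCCCCCC=O)N1C(=O)OC(C)(C)C | intermediate
21 | tert-butyl (2S,3S,6R)-6-{23-[(2R,5S,6S)-1-(tert-butoxycarbonyl)-5-hydroxy-6-methylpiperidin-2-yl]-13-formyl-12-hydroxytricosyl}-3-hydroxy-2-methylpiperidine-1-carboxylate (aldol adduct, mixture at chain C12 and C13) | C[C@H]1[C@@H](O)CC[C@@H](CCCCCCCCCCCC(O)C(C=O)CCCCCCCCCC[C@@H]2CC[C@H](O)[C@H](C)N2C(=O)OC(C)(C)C)N1C(=O)OC(C)(C)C | intermediate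
22 | tert-butyl (2S,3S,6R)-6-{(12E)-23-[(2R,5S,6S)-1-(tert-butoxycarbonyl)-5-hydroxy-6-methylpiperidin-2-yl]-13-formyltricos-12-en-1-yl}-3-hydroxy-2-methylpiperidine-1-carboxylate (N,N'-di-Boc target) | C[C@H]1[C@@H](O)CC[C@@H](CCCCCCCCCCC/C=C(/C=O)CCCCCCCCCC[C@@H]2CC[C@H](O)[C@H](C)N2C(=O)OC(C)(C)C)N1C(=O)OC(C)(C)C | intermediate
23 | (2E)-2-{10-[(2R,5S,6S)-5-hydroxy-6-methylpiperidin-2-yl]decyl}-14-[(2R,5S,6S)-5-hydroxy-6-methylpiperidin-2-yl]tetradec-2-enal | C[C@@H]1N[C@H](CCCCCCCCCCC/C=C(/C=O)CCCCCCCCCC[C@@H]2CC[C@H](O)[C@H](C)N2)CC[C@@H]1O | target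

**Summary and risks**

Total step count: 12. Longest linear sequence: 12 steps (steps 1–12 from 12-bromododecan-1-ol; 3, 6 and 9 are commercial inputs).

Steps most likely to fail:

Step 7. Ionisation of the tertiary N-Boc hemiaminal may be slow from the open enedione form or be accompanied by loss of the carbamate under the Lewis acid. Hydride delivery may also be poorly face-selective or occur at C4 instead of C6. The fallback sets out from 11 and comes back at 19; it changes the nitrogen activator from carbamate to a sulfonyl group made from the auxiliary itself. Treating 11 with excess mCPBA should oxidise sulfur to the tert-butylsulfonamide and ring-expand the furan in the same flask to (2S)-6-[12-(benzyloxy)dodecyl]-1-(tert-butylsulfonyl)-6-hydroxy-2-methyl-1,6-dihydropyridin-3(2H)-one F1. The acid-stable sulfonamide tolerates forcing ionic hydrogenation (Et3SiH with BF3·OEt2 or TFA), which should give the 2,6-cis N-sulfonyl dihydropyridinone F2. Luche reduction should then give the N-sulfonyl allylic alcohol F3, and hydrogenation with hydrogenolysis the N-sulfonyl diol F4. TfOH/anisole in CH2Cl2 at 0 °C should remove the sulfonyl group to give (2S,3S,6R)-6-(12-hydroxydodecyl)-2-methylpiperidin-3-ol F5, and N-selective acylation with Boc2O leads back to 19.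

Step 11. The condensation may not stop at the dimer (enamine Michael addition to the enal formed, higher oligomers), may stall at the aldol stage, or may give E/Z mixtures. The fallback sets out from 20 and comes back at 23; it is a directed aldol with a preformed nucleophile. Silylation of 20 (TESCl, imidazole, DMF) gives the C3-O-triethylsilyl aldehyde F6. Half of it is condensed with cyclohexylamine (molecular sieves) to the N-cyclohexyl aldimine F7. This is deprotonated with LDA (THF, −78 °C) and combined with the other half of F6 to give the β-hydroxy imine F8, which is not isolated. Aqueous oxalic acid then hydrolyses the imine and dehydrates the adduct to the bis-O-triethylsilyl bis-N-Boc (E)-enal F9. Under the conditions of step 12 (TFA, wet CH2Cl2) this loses the silyl and Boc groups and gives 23.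

Step 4. Ketimine formation from the electron-rich, enolisable furyl ketone may be incomplete, and facial selectivity in the hydride delivery may be modest. The fallback sets out from 5 and comes back at 13; it creates the stereocentre by C–C instead of C–H bond formation. Lithiation of 5 and formylation (n-BuLi; DMF) gives 5-[12-(benzyloxy)dodecyl]furan-2-carbaldehyde F10. Condensation with (R)-2-methylpropane-2-sulfinamide (CuSO4 or Ti(OEt)4) gives the (R,E)-N-sulfinyl aldimine F11. MeMgBr in CH2Cl2 at −48 °C should add through the magnesium-chelated chair transition state to give the (R)-sulfinyl (S)-carbon sulfinamide F12, the sulfur epimer of 11. Under the conditions of step 5 this gives 13.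

Further compounds

F1 | step 7 | (2S)-6-[12-(benzyloxy)dodecyl]-1-(tert-butylsulfonyl)-6-hydroxy-2-methyl-1,6-dihydropyridin-3(2H)-one | C[C@H]1C(=O)C=CC(O)(CCCCCCCCCCCCOCc2ccccc2)N1S(=O)(=O)C(C)(C)C
F2 | step 7 | (2S,6R)-6-[12-(benzyloxy)dodecyl]-1-(tert-butylsulfonyl)-2-methyl-1,6-dihydropyridin-3(2H)-one | C[C@H]1C(=O)C=C[C@@H](CCCCCCCCCCCCOCc2ccccc2)N1S(=O)(=O)C(C)(C)C
F3 | step 7 | (2S,3S,6R)-6-[12-(benzyloxy)dodecyl]-1-(tert-butylsulfonyl)-2-methyl-1,2,3,6-tetrahydropyridin-3-ol | C[C@H]1[C@@H](O)C=C[C@@H](CCCCCCCCCCCCOCc2ccccc2)N1S(=O)(=O)C(C)(C)C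
F4 | step 7 | (2S,3S,6R)-1-(tert-butylsulfonyl)-6-(12-hydroxydodecyl)-2-methylpiperidin-3-ol | C[C@H]1[C@@H](O)CC[C@@H](CCCCCCCCCCCCO)N1S(=O)(=O)C(C)(C)C
F5 | step 7 | (2S,3S,6R)-6-(12-hydroxydodecyl)-2-methylpiperidin-3-ol | C[C@H]1[C@@H](O)CC[C@@H](CCCCCCCCCCCCO)N1
F6 | step 11 | tert-butyl (2S,3S,6R)-2-methyl-6-(12-oxododecyl)-3-[(triethylsilyl)oxy]piperidine-1-carboxylate | C[C@H]1[C@@H](O[Si](CC)(CC)CC)CC[C@@H](CCCCCCCCCCCC=O)N1C(=O)OC(C)(C)C
F7 | step 11 | tert-butyl (2S,3S,6R)-6-[(12E)-12-(cyclohexylimino)dodecyl]-2-methyl-3-[(triethylsilyl)oxy]piperidine-1-carboxylate | C[C@H]1[C@@H](O[Si](CC)(CC)CC)CC[C@@H](CCCCCCCCCCC/C=N/C2CCCCC2)N1C(=O)OC(C)(C)C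
F8 | step 11 | β-hydroxy N-cyclohexyl imine adduct of F7 and F6 (bis-O-triethylsilyl, bis-N-Boc, mixture at the two new centres) | C[C@H]1[C@@H](O[Si](CC)(CC)CC)CC[C@@H](CCCCCCCCCCCC(O)C(/C=N/C2CCCCC2)CCCCCCCCCC[C@@H]2CC[C@H](O[Si](CC)(CC)CC)[C@H](C)N2C(=O)OC(C)(C)C)N1C(=O)OC(C)(C)C
F9 | step 11 | bis-O-triethylsilyl ether of 22 | C[C@H]1[C@@H](O[Si](CC)(CC)CC)CC[C@@H](CCCCCCCCCCC/C=C(/C=O)CCCCCCCCCC[C@@H]2CC[C@H](O[Si](CC)(CC)CC)[C@H](C)N2C(=O)OC(C)(C)C)N1C(=O)OC(C)(C)C
F10 | step 4 | 5-[12-(benzyloxy)dodecyl]furan-2-carbaldehyde | O=Cc1ccc(CCCCCCCCCCCCOCc2ccccc2)o1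
F11 | step 4 | (R)-N-[(E)-{5-[12-(benzyloxy)dodecyl]furan-2-yl}methylidene]-2-methylpropane-2-sulfinamide | CC(C)(C)[S@@](=O)/N=C/c1ccc(CCCCCCCCCCCCOCc2ccccc2)o1
F12 | step 4 | (R)-N-[(1S)-1-{5-[12-(benzyloxy)dodecyl]furan-2-yl}ethyl]-2-methylpropane-2-sulfinamide | CC(C)(C)[S@@](=O)N[C@@H](C)c1ccc(CCCCCCCCCCCCOCc2ccccc2)o1
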